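**Plan**
- Retrosynthesis: the enal, the two esters and the side-chain carbinol are taken back to bromo diol 11; the C5 acetyl comes from the aryl bromide (Br/Li exchange, Weinreb amide) and the carbinol from a CBS reduction.
- The cis C2/C3 pair is tied up as the cis-fused α-methylene-γ-lactone 10 (the C3 oxygen joined to the future aldehyde carbon). 10 is cut at the C3a–C3 bond to the acetal ester 6, which is cut at O1–C2 (allylic etherification) and at C2–C(vinyl) (Morita–Baylis–Hillman).
- Forward: chain by MBH, then aryl ether, then lactone ring and dihydrofuran ring in one flask (step 4), then reductive opening of the lactone, side chain, acyl groups, enal.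
- Stereochemistry: C2 from the chiral ligand in the Pd-catalysed etherification; C3 from C2 through the forced cis 5/5 ring fusion in step 4; the benzylic carbinol from the CBS catalyst.
- Enabling feature: the C3 oxygen and the carbonyl carbon of the C2 acrolein unit are 1,4-related (O–C3–C2–C(=CH2)–CHO), so they can share a five-membered lactone whose acetal carbon is C3. As an acyloxycarbenium ion this carbon lies three atoms from the ortho carbon C3a of the aryl ether on C2.

Key step: step 4

Remark: the ligand enantiomer that favours the (R) ether in step 3 is assigned by a test reaction.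

Atom numbers C2, C3, C3a and C5 refer to the benzofuran numbering of the target.

Step 1
Reactants: 1 tert-butyl acrylate; 2 2,2-dimethoxyacetaldehyde (60% solution in water)
Product: 3 tert-butyl 2-(1-hydroxy-2,2-dimethoxyethyl)prop-2-enoate (racemic)
Conditions: DABCO (1 equiv), 1,4-dioxane/H2O, rt
Reagents that add atoms: none
Why: Morita–Baylis–Hillman reaction, in which the DABCO–acrylate enolate is trapped by the electrophilic α,α-dialkoxy aldehyde; the carbinol is made racemic on purpose because step 3 is stereoconvergent.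

Step 2
Reactants: 3 tert-butyl 2-(1-hydroxy-2,2-dimethoxyethyl)prop-2-enoate
Product: 4 tert-butyl 2-[2,2-dimethoxy-1-(methoxycarbonyloxy)ethyl]prop-2-enoate (racemic)
Conditions: ClCO2Me, pyridine, DMAP (cat.), CH2Cl2, 0 °C
Reagents that add atoms: methyl chloroformate, COC(=O)Cl
Why: Standard carbonate formation at the secondary allylic alcohol installs the leaving group that zerovalent palladium ionises in step 3.

Step 3
Reactants: 4 tert-butyl 2-[2,2-dimethoxy-1-(methoxycarbonyloxy)ethyl]prop-2-enoate; 5 4-bromophenol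
Product: 6 tert-butyl 2-[(1R)-1-(4-bromophenoxy)-2,2-dimethoxyethyl]prop-2-enoate
Conditions: Pd2(dba)3·CHCl3 (2 mol%), trans-N,N′-bis[2-(diphenylphosphino)benzoyl]cyclohexane-1,2-diamine (6 mol%, the antipode that furnishes the (R) ether), CH2Cl2, rt
Reagents that add atoms: none
Why: Pd-catalysed dynamic kinetic asymmetric allylic etherification (Tsuji–Trost type), known for Baylis–Hillman carbonates with phenols: both enantiomers of 4 ionise to π-allyl complexes that interconvert through the σ-allyl form at the CH2 terminus, and the chiral ligand directs phenoxide to the substituted terminus of one of them, which sets the (R) center that becomes C2.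

Step 4
Reactants: 6 tert-butyl 2-[(1R)-1-(4-bromophenoxy)-2,2-dimethoxyethyl]prop-2-enoate
Product: 10 (3aR,8bR)-7-bromo-3-methylidene-3a,8b-dihydrofuro[3,2-b][1]benzofuran-2(3H)-one, via carboxylic acid 7 (not isolated), via methoxy lactone 8 (not isolated), via acyloxycarbenium ion 9 (not isolated)
Conditions: TFA/CH2Cl2 (1:4), 0 °C to rt; evaporate; CF3SO3H (20 mol%), (CF3)2CHOH/CH2Cl2, 0 °C to rt
Reagents that add atoms: none
Why: TFA cleaves the tert-butyl ester to acid 7 and ionises the dimethyl acetal, the carboxyl group closes onto the methoxycarbenium carbon (5-exo-trig, C–O bond) to give pseudo-ester 8, and CF3SO3H in the ionising, non-nucleophilic fluoro alcohol expels the second methoxy group to give acyloxycarbenium ion 9, which is attacked by the ortho carbon of the aryl ether. The closest known reaction type is the Friedel–Crafts arylation of pseudo-acids and pseudo-esters of γ-oxo acids (3-hydroxyphthalide or mucohalic acids with arenes), together with the acid cyclisation of aryloxyacetaldehyde acetals, which builds the same O–C–C–aryl five-membered ring. The dihydrofuran ring closes 5-exo-trig with respect to the C=O+ bond of 9 (endo with respect to the arene π bond) and forms the C3a–C3 bond. The new stereocenter C3 is controlled by the (R) center at C2 alone: the lactone oxygen and the aryl ether oxygen can be bridged by two five-membered rings only in a cis fusion, so the arene must add to the face of the planar cation on which the aryloxy group sits, and both C5 epimers of 8 converge on the same ion. The step needs C-arylation to win over proton loss from C2 and over intermolecular attack; the three-atom distance between arene and cation and the blocked para position (bromine, which also leaves the ring nucleophilic enough and later becomes the acetyl group) should secure this, and the two ortho positions are equivalent.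

Step 5
Reactants: 10 (3aR,8bR)-7-bromo-3-methylidene-3a,8b-dihydrofuro[3,2-b][1]benzofuran-2(3H)-one
Product: 11 (2R,3R)-5-bromo-2-(3-hydroxyprop-1-en-2-yl)-2,3-dihydro-1-benzofuran-3-ol
Conditions: i-Bu2AlH (4.5 equiv), CH2Cl2, −78 to −20 °C; aq. potassium sodium tartrate
Reagents that add atoms: none
Why: i-Bu2AlH reduces the α-methylene lactone by 1,2-addition through the lactol to the diol, which cuts the temporary tether at its acyl carbon and leaves the C3–O bond, both stereocenters and the aryl bromide untouched (lactone reduction).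

Step 6
Reactants: 11 (2R,3R)-5-bromo-2-(3-hydroxyprop-1-en-2-yl)-2,3-dihydro-1-benzofuran-3-ol
Product: 12 (2R,3R)-5-bromo-2-[3-(tert-butyldimethylsilyloxy)prop-1-en-2-yl]-2,3-dihydro-1-benzofuran-3-ol
Conditions: TBSCl (1.05 equiv), imidazole, CH2Cl2, −20 to 0 °C
Reagents that add atoms: tert-butyldimethylsilyl chloride, CC(C)(C)[Si](C)(C)Cl
Why: The primary allylic hydroxyl should be silylated much faster than the secondary benzylic one, which is flanked by the cis substituent on C2 (selective silylation).

Step 7
Reactants: 12 (2R,3R)-5-bromo-2-[3-(tert-butyldimethylsilyloxy)prop-1-en-2-yl]-2,3-dihydro-1-benzofuran-3-ol; 13 N-methoxy-N-methylacetamide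
Product: 14 1-{(2R,3R)-2-[3-(tert-butyldimethylsilyloxy)prop-1-en-2-yl]-3-hydroxy-2,3-dihydro-1-benzofuran-5-yl}ethan-1-one
Conditions: n-BuLi (2.2 equiv), THF, −78 °C; then 13, −78 to 0 °C; aq. NH4Cl
Reagents that add atoms: none
Why: After deprotonation of the hydroxyl, bromine–lithium exchange at −78 °C is faster than deprotonation next to the ether oxygen, and the aryllithium is acylated only once because the chelated tetrahedral adduct of the Weinreb amide survives until work-up (halogen–metal exchange, Weinreb ketone synthesis).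

Step 8
Reactants: 14 1-{(2R,3R)-2-[3-(tert-butyldimethylsilyloxy)prop-1-en-2-yl]-3-hydroxy-2,3-dihydro-1-benzofuran-5-yl}ethan-1-one; 15 3-methylbutanoyl chloride
Product: 16 (2R,3R)-5-acetyl-2-[3-(tert-butyldimethylsilyloxy)prop-1-en-2-yl]-2,3-dihydro-1-benzofuran-3-yl 3-methylbutanoate
Conditions: pyridine, DMAP (cat.), CH2Cl2, 0 °C
Reagents that add atoms: none
Why: DMAP-catalysed acylation of the secondary benzylic alcohol proceeds with retention at C3; mild base and low temperature are chosen because the cis 3-acyloxy group can be lost to the aromatic benzofuran under stronger base or heat.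

Step 9
Reactants: 16 (2R,3R)-5-acetyl-2-[3-(tert-butyldimethylsilyloxy)prop-1-en-2-yl]-2,3-dihydro-1-benzofuran-3-yl 3-methylbutanoate
Product: 17 (2R,3R)-2-[3-(tert-butyldimethylsilyloxy)prop-1-en-2-yl]-5-[(1S)-1-hydroxyethyl]-2,3-dihydro-1-benzofuran-3-yl 3-methylbutanoate
Conditions: (R)-2-methyl-CBS-oxazaborolidine (20 mol%), catecholborane, toluene, −78 to −40 °C
Reagents that add atoms: none
Why: Corey–Bakshi–Shibata reduction, in which the (R)-oxazaborolidine distinguishes aryl from methyl and delivers hydride to the Re face of the ketone to set the (S) carbinol; catecholborane at low temperature should not touch the ester, the silyl ether or the 1,1-disubstituted alkene.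

Step 10
Reactants: 17 (2R,3R)-2-[3-(tert-butyldimethylsilyloxy)prop-1-en-2-yl]-5-[(1S)-1-hydroxyethyl]-2,3-dihydro-1-benzofuran-3-yl 3-methylbutanoate; 18 3-methylbut-2-enoyl chloride
Product: 19 (1S)-1-{(2R,3R)-2-[3-(tert-butyldimethylsilyloxy)prop-1-en-2-yl]-3-(3-methylbutanoyloxy)-2,3-dihydro-1-benzofuran-5-yl}ethyl 3-methylbut-2-enoate
Conditions: pyridine, DMAP (cat.), CH2Cl2, 0 °C
Reagents that add atoms: none
Why: Acylation of the benzylic alcohol leaves its C–O bond intact (retention), and pyridine in place of a stronger amine base avoids vinylketene formation and deconjugation of the senecioyl group.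

Step 11
Reactants: 19 (1S)-1-{(2R,3R)-2-[3-(tert-butyldimethylsilyloxy)prop-1-en-2-yl]-3-(3-methylbutanoyloxy)-2,3-dihydro-1-benzofuran-5-yl}ethyl 3-methylbut-2-enoate
Product: 20 (1S)-1-{(2R,3R)-2-(3-hydroxyprop-1-en-2-yl)-3-(3-methylbutanoyloxy)-2,3-dihydro-1-benzofuran-5-yl}ethyl 3-methylbut-2-enoate
Conditions: HF·pyridine, pyridine, THF, 0 °C to rt
Reagents that add atoms: none
Why: Pyridine-buffered HF cleaves the primary silyl ether without base, so neither ester should migrate or eliminate (fluoride desilylation).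

Step 12
Reactants: 20 (1S)-1-{(2R,3R)-2-(3-hydroxyprop-1-en-2-yl)-3-(3-methylbutanoyloxy)-2,3-dihydro-1-benzofuran-5-yl}ethyl 3-methylbut-2-enoate
Product: 21 (1S)-1-{(2R,3R)-3-(3-methylbutanoyloxy)-2-(3-oxoprop-1-en-2-yl)-2,3-dihydro-1-benzofuran-5-yl}ethyl 3-methylbut-2-enoate (target)
Conditions: Dess–Martin periodinane, CH2Cl2, 0 °C to rt
Reagents that add atoms: none
Why: Dess–Martin oxidation converts the primary allylic alcohol into the α-substituted acrolein under non-basic conditions that should leave both esters and the C2 and C3 stereocenters untouched.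

**Compound list**
1 | tert-butyl acrylate | C=CC(=O)OC(C)(C)C | starting material
2 | 2,2-dimethoxyacetaldehyde | COC(OC)C=O | starting material
3 | tert-butyl 2-(1-hydroxy-2,2-dimethoxyethyl)prop-2-enoate (racemic) | C=C(C(=O)OC(C)(C)C)C(O)C(OC)OC | intermediate
4 | tert-butyl 2-[2,2-dimethoxy-1-(methoxycarbonyloxy)ethyl]prop-2-enoate (racemic) | C=C(C(=O)OC(C)(C)C)C(OC(=O)OC)C(OC)OC | intermediate
5 | 4-bromophenol | Oc1ccc(Br)cc1 | starting material
6 | tert-butyl 2-[(1R)-1-(4-bromophenoxy)-2,2-dimethoxyethyl]prop-2-enoate | C=C(C(=O)OC(C)(C)C)[C@H](C(OC)OC)Oc1ccc(Br)cc1 | intermediate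
7 | 2-[(1R)-1-(4-bromophenoxy)-2,2-dimethoxyethyl]prop-2-enoic acid | C=C(C(=O)O)[C@H](C(OC)OC)Oc1ccc(Br)cc1 | intermediate
8 | (4R)-4-(4-bromophenoxy)-5-methoxy-3-methylideneoxolan-2-one (both C5 epimers) | C=C1C(=O)OC(OC)[C@@H]1Oc2ccc(Br)cc2 | intermediate
9 | (4R)-4-(4-bromophenoxy)-3-methylidene-2-oxo-3,4-dihydro-2H-furan-1-ium (acyloxycarbenium ion) | C=C1C(=O)[O+]=C[C@@H]1Oc2ccc(Br)cc2 | intermediate
10 | (3aR,8bR)-7-bromo-3-methylidene-3a,8b-dihydrofuro[3,2-b][1]benzofuran-2(3H)-one (cis-fused) | C=C1C(=O)O[C@@H]2c3cc(Br)ccc3O[C@H]12 | intermediate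
11 | (2R,3R)-5-bromo-2-(3-hydroxyprop-1-en-2-yl)-2,3-dihydro-1-benzofuran-3-ol | C=C(CO)[C@H]1Oc2ccc(Br)cc2[C@H]1O | intermediate
12 | (2R,3R)-5-bromo-2-[3-(tert-butyldimethylsilyloxy)prop-1-en-2-yl]-2,3-dihydro-1-benzofuran-3-ol | C=C(CO[Si](C)(C)C(C)(C)C)[C@H]1Oc2ccc(Br)cc2[C@H]1O | intermediate
13 | N-methoxy-N-methylacetamide | CC(=O)N(C)OC | starting material
14 | 1-{(2R,3R)-2-[3-(tert-butyldimethylsilyloxy)prop-1-en-2-yl]-3-hydroxy-2,3-dihydro-1-benzofuran-5-yl}ethan-1-one | C=C(CO[Si](C)(C)C(C)(C)C)[C@H]1Oc2ccc(C(C)=O)cc2[C@H]1O | intermediate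
15 | 3-methylbutanoyl chloride | CC(C)CC(=O)Cl | starting material
16 | (2R,3R)-5-acetyl-2-[3-(tert-butyldimethylsilyloxy)prop-1-en-2-yl]-2,3-dihydro-1-benzofuran-3-yl 3-methylbutanoate | C=C(CO[Si](C)(C)C(C)(C)C)[C@H]1Oc2ccc(C(C)=O)cc2[C@H]1OC(=O)CC(C)C | intermediate
17 | (2R,3R)-2-[3-(tert-butyldimethylsilyloxy)prop-1-en-2-yl]-5-[(1S)-1-hydroxyethyl]-2,3-dihydro-1-benzofuran-3-yl 3-methylbutanoate | C=C(CO[Si](C)(C)C(C)(C)C)[C@H]1Oc2ccc([C@H](C)O)cc2[C@H]1OC(=O)CC(C)C | intermediate
18 | 3-methylbut-2-enoyl chloride | CC(C)=CC(=O)Cl | starting material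
19 | (1S)-1-{(2R,3R)-2-[3-(tert-butyldimethylsilyloxy)prop-1-en-2-yl]-3-(3-methylbutanoyloxy)-2,3-dihydro-1-benzofuran-5-yl}ethyl 3-methylbut-2-enoate | C=C(CO[Si](C)(C)C(C)(C)C)[C@H]1Oc2ccc([C@H](C)OC(=O)C=C(C)C)cc2[C@H]1OC(=O)CC(C)C | intermediate
20 | (1S)-1-{(2R,3R)-2-(3-hydroxyprop-1-en-2-yl)-3-(3-methylbutanoyloxy)-2,3-dihydro-1-benzofuran-5-yl}ethyl 3-methylbut-2-enoate | C=C(CO)[C@H]1Oc2ccc([C@H](C)OC(=O)C=C(C)C)cc2[C@H]1OC(=O)CC(C)C | intermediate
21 | (1S)-1-{(2R,3R)-3-(3-methylbutanoyloxy)-2-(3-oxoprop-1-en-2-yl)-2,3-dihydro-1-benzofuran-5-yl}ethyl 3-methylbut-2-enoate | C=C(C=O)[C@H]1Oc2ccc([C@H](C)OC(=O)C=C(C)C)cc2[C@H]1OC(=O)CC(C)C | target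

Total step count: 12. Longest linear sequence: 12 steps (from 1 and 2 to 21).

**Steps most likely to fail**

Step 4. The cation may lose the proton on C2 instead of being arylated, which would give a furanone and erode the C2 center. The product may also ionise at C3 under the acid and aromatise, and the ring closure may be slow because the arene is only moderately nucleophilic. The fallback reverses the polarity of the ring closure. It sets out from 4: the etherification of step 3 is run with 4-bromo-2-iodophenol to give tert-butyl 2-[(1R)-1-(4-bromo-2-iodophenoxy)-2,2-dimethoxyethyl]prop-2-enoate F1. The acetal is unmasked (In(OTf)3 cat., wet acetone, rt) to tert-butyl 2-[(1R)-1-(4-bromo-2-iodophenoxy)-2-oxoethyl]prop-2-enoate F2, which is used cold and crude. A Nozaki–Hiyama–Kishi cyclisation (CrCl2, NiCl2 cat., DMF, rt) adds the aryl iodide to the aldehyde and forms the same C3a–C3 bond, giving tert-butyl 2-[(2R)-5-bromo-3-hydroxy-2,3-dihydro-1-benzofuran-2-yl]prop-2-enoate F3 as a mixture of C3 epimers. TFA in CH2Cl2 then removes the tert-butyl group; only the cis epimer can lactonise, so the route comes back at 10, and the trans hydroxy acid is removed by a NaHCO3 wash.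

Step 3. Phenoxide may attack the unsubstituted allyl terminus, facial discrimination may be insufficient, the σ-allyl complex may lose methoxide from the acetal, or the product ether may re-ionise and equilibrate. The fallback replaces palladium by chiral Lewis-base catalysis. It sets out from 3, which is converted (Boc2O, DMAP cat., CH2Cl2) into tert-butyl 2-[1-(tert-butoxycarbonyloxy)-2,2-dimethoxyethyl]prop-2-enoate F4. With 5 and (DHQD)2PHAL (or its pseudo-enantiomer, as the sense of induction requires) in toluene, F4 undergoes the SN2′/SN2′ sequence through the allylic ammonium salt, which is branched-selective by mechanism, and the route comes back at 6.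

Step 7. The base may deprotonate the allylic C2–H next to oxygen and open the ring, or the aryllithium may be quenched by proton transfer from the Weinreb amide. The fallback replaces the organolithium by a cross-coupling. It sets out from 12: Stille coupling with Bu3Sn–C(OEt)=CH2 (PdCl2(PPh3)2, toluene, 80 °C) gives (2R,3R)-2-[3-(tert-butyldimethylsilyloxy)prop-1-en-2-yl]-5-(1-ethoxyethenyl)-2,3-dihydro-1-benzofuran-3-ol F5, and brief hydrolysis of the enol ether (dilute HCl, THF, 0 °C) brings the route back at 14.

Further compounds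
F1 | step 4 | tert-butyl 2-[(1R)-1-(4-bromo-2-iodophenoxy)-2,2-dimethoxyethyl]prop-2-enoate | C=C(C(=O)OC(C)(C)C)[C@H](C(OC)OC)Oc1ccc(Br)cc1I
F2 | step 4 | tert-butyl 2-[(1R)-1-(4-bromo-2-iodophenoxy)-2-oxoethyl]prop-2-enoate | C=C(C(=O)OC(C)(C)C)[C@H](C=O)Oc1ccc(Br)cc1I
F3 | step 4 | tert-butyl 2-[(2R)-5-bromo-3-hydroxy-2,3-dihydro-1-benzofuran-2-yl]prop-2-enoate (C3 epimers) | C=C(C(=O)OC(C)(C)C)[C@H]1Oc2ccc(Br)cc2C1O
F4 | step 3 | tert-butyl 2-[1-(tert-butoxycarbonyloxy)-2,2-dimethoxyethyl]prop-2-enoate (racemic) | C=C(C(=O)OC(C)(C)C)C(OC(=O)OC(C)(C)C)C(OC)OC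
F5 | step 7 | (2R,3R)-2-[3-(tert-butyldimethylsilyloxy)prop-1-en-2-yl]-5-(1-ethoxyethenyl)-2,3-dihydro-1-benzofuran-3-ol | C=C(CO[Si](C)(C)C(C)(C)C)[C@H]1Oc2ccc(C(=C)OCC)cc2[C@H]1O
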